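**Retrosynthetic overview**
- Kuwanon B is traced back to its tris-allyl ether, and this to a 5,7-difluoroflavone whose two C–F bonds are exchanged for C–O bonds by allyloxide.
- Feature used: in ring A, O1 sits on C8a, the carbon next to C4a that carries the C4 carbonyl, and the oxygens on C5 and C7 are ortho and para to that carbonyl. A symmetrical 2,4,6-trifluorobenzoyl unit can therefore stand for ring A: one ortho fluoride is the leaving group for O1–C8a, the other two fluorides are latent hydroxyls.
- Ring C is cut at C3–C4 and at O1–C8a, giving 2,4,6-trifluorobenzoyl chloride and a ring B ketone that already carries the prenyl group on the future C3.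
- The ring B ketone comes from 2,4-dihydroxyacetophenone by chromenylation with prenal, O-allylation and enolate prenylation.
- Ring order: ring B is bought, the dimethylpyran ring is fused on first (step 1), ring A is bought as the fluoroarene, and ring C is closed last (step 4).

Key step: step 4

Assumption: flavone numbering (O1, C2, C3, C4, C4a, C5 to C8, C8a) is used for ring A and ring C; the 1,3-diketone of the key step is drawn in its keto form although it is present as its enolate, and its single sp3 centre is racemic and disappears on ring closure.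

**Step 1**
Reactants: 1 2,4-dihydroxyacetophenone; 2 3-methylbut-2-enal (prenal)
Product: 3 1-(5-hydroxy-2,2-dimethyl-2H-chromen-6-yl)ethan-1-one
Conditions: pyridine, 120 °C
Reagents that add atoms: none
Why: Chromenylation of a resorcinol by an enal (aldol-type condensation at the carbon between the two hydroxyls, dehydration and oxa-6π electrocyclisation) should close through the 4-hydroxyl, because the 2-hydroxyl stays hydrogen-bonded to the acetyl group, so the angular 5-hydroxy-6-acetyl chromene is expected.

**Step 2**
Reactants: 3 1-(5-hydroxy-2,2-dimethyl-2H-chromen-6-yl)ethan-1-one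
Product: 4 1-[5-(allyloxy)-2,2-dimethyl-2H-chromen-6-yl]ethan-1-one
Conditions: allyl bromide, K2CO3, DMF, 60 °C
Reagents that add atoms: allyl bromide, C=CCBr
Why: Williamson ether synthesis; the hydrogen-bonded phenol reacts slowly but should be fully alkylated by a reactive allylic bromide in DMF, and carbonate does not touch the ketone α-protons.

**Step 3**
Reactants: 4 1-[5-(allyloxy)-2,2-dimethyl-2H-chromen-6-yl]ethan-1-one; 5 1-bromo-3-methylbut-2-ene (prenyl bromide)
Product: 6 1-[5-(allyloxy)-2,2-dimethyl-2H-chromen-6-yl]-5-methylhex-4-en-1-one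
Conditions: LiN(iPr)2 (1.05 equiv), THF, −78 °C; then 5 (0.95 equiv), −78 to 0 °C
Reagents that add atoms: none
Why: Kinetic lithium enolate alkylation of an aryl methyl ketone at the primary carbon of an allylic bromide; low temperature and a slight deficit of 5 should hold back a second alkylation.

**Step 4**
Reactants: 6 1-[5-(allyloxy)-2,2-dimethyl-2H-chromen-6-yl]-5-methylhex-4-en-1-one; 7 2,4,6-trifluorobenzoyl chloride
Product: 9 2-[5-(allyloxy)-2,2-dimethyl-2H-chromen-6-yl]-5,7-difluoro-3-(3-methylbut-2-enyl)-4H-chromen-4-one, via 2-prenyl-1,3-diketone 8 (not isolated)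
Conditions: LiN(SiMe3)2 (2.1 equiv), THF, −78 to −20 °C; 7 (0.95 equiv), −78 to 0 °C; then DMF, K2CO3, 70 °C
Reagents that add atoms: none
Why: LiN(SiMe3)2 turns 6 into its lithium enolate, whose α-carbon attacks the acid chloride 7 (addition–elimination at the acyl carbon, bond C3–C4), and the second equivalent of amide at once deprotonates the resulting 2-prenyl 1,3-diketone 8, which draws the equilibrium to the diketonate. On warming in DMF with K2CO3 the enolate oxygen on the ring B side should add to one ortho C–F carbon of the trifluorophenyl ring and fluoride should leave from a Meisenheimer anion stabilised by the ortho carbonyl and the two other fluorines; this makes O1–C8a and closes ring C in a 6-exo-trig addition–elimination. The closest known reaction type is the one-pot acylation of ketone enolates with 2-fluorobenzoyl chlorides followed by intramolecular nucleophilic aromatic substitution to chromones and flavones, a halide-based relative of the Baker–Venkataraman flavone synthesis. No stereocentre is created, since the only sp3 centre of 8 becomes the trigonal C3. C-acylation over O-acylation is secured by keeping the lithium enolate in slight excess over 7, so that any enol ester passes its acyl group to free enolate and the material drains into the stabilised diketonate. The closure has no regiochemical choice: the two ortho fluorines are equivalent, attack through C3 or through the C4 oxygen would need a four-membered ring, and the ring B oxygen is masked as its allyl ether and cannot compete as a phenoxide.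

**Step 5**
Reactants: 9 2-[5-(allyloxy)-2,2-dimethyl-2H-chromen-6-yl]-5,7-difluoro-3-(3-methylbut-2-enyl)-4H-chromen-4-one
Product: 11 5,7-bis(allyloxy)-2-[5-(allyloxy)-2,2-dimethyl-2H-chromen-6-yl]-3-(3-methylbut-2-enyl)-4H-chromen-4-one, via 7-allyloxy-5-fluoroflavone 10 (not isolated)
Conditions: allyl alcohol (excess), NaH (4 equiv), DMF, 0 to 60 °C
Reagents that add atoms: allyl alcohol, C=CCO
Why: Twofold nucleophilic aromatic substitution (addition–elimination) by NaOCH2CH=CH2 at the fluorides para (C7) and ortho (C5) to the C4 carbonyl; C2 is shielded by the aryl and prenyl groups against conjugate attack of the alkoxide.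

**Step 6**
Reactants: 11 5,7-bis(allyloxy)-2-[5-(allyloxy)-2,2-dimethyl-2H-chromen-6-yl]-3-(3-methylbut-2-enyl)-4H-chromen-4-one
Product: 12 kuwanon B
Conditions: Pd(PPh3)4 (5 mol %), morpholine (10 equiv), THF, 25 °C
Reagents that add atoms: none
Why: Zerovalent palladium ionises each aryl allyl ether to a π-allyl complex that morpholine traps (Tsuji–Trost deallylation), under neutral conditions that should leave the prenyl group, the chromene ring and the free phenols untouched.

**Compound list**
1 | 2,4-dihydroxyacetophenone | CC(=O)c1ccc(O)cc1O | starting material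
2 | 3-methylbut-2-enal (prenal) | CC(C)=CC=O | starting material
3 | 1-(5-hydroxy-2,2-dimethyl-2H-chromen-6-yl)ethan-1-one | CC(=O)c1ccc2c(c1O)C=CC(C)(C)O2 | intermediate
4 | 1-[5-(allyloxy)-2,2-dimethyl-2H-chromen-6-yl]ethan-1-one | CC(=O)c1ccc2c(c1OCC=C)C=CC(C)(C)O2 | intermediate
5 | 1-bromo-3-methylbut-2-ene (prenyl bromide) | CC(C)=CCBr | starting material
6 | 1-[5-(allyloxy)-2,2-dimethyl-2H-chromen-6-yl]-5-methylhex-4-en-1-one | CC(C)=CCCC(=O)c1ccc2c(c1OCC=C)C=CC(C)(C)O2 | intermediate
7 | 2,4,6-trifluorobenzoyl chloride | O=C(Cl)c1c(F)cc(F)cc1F | starting material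
8 | 1-[5-(allyloxy)-2,2-dimethyl-2H-chromen-6-yl]-2-(3-methylbut-2-enyl)-3-(2,4,6-trifluorophenyl)propane-1,3-dione (racemic, present as its enolate, not isolated) | CC(C)=CCC(C(=O)c1c(F)cc(F)cc1F)C(=O)c1ccc2c(c1OCC=C)C=CC(C)(C)O2 | intermediate
9 | 2-[5-(allyloxy)-2,2-dimethyl-2H-chromen-6-yl]-5,7-difluoro-3-(3-methylbut-2-enyl)-4H-chromen-4-one | CC(C)=CCc1c(-c2ccc3c(c2OCC=C)C=CC(C)(C)O3)oc2cc(F)cc(F)c2c1=O | intermediate
10 | 7-(allyloxy)-2-[5-(allyloxy)-2,2-dimethyl-2H-chromen-6-yl]-5-fluoro-3-(3-methylbut-2-enyl)-4H-chromen-4-one (not isolated; the para fluoride at C7 is expected to be exchanged first) | CC(C)=CCc1c(-c2ccc3c(c2OCC=C)C=CC(C)(C)O3)oc2cc(OCC=C)cc(F)c2c1=O | intermediate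
11 | 5,7-bis(allyloxy)-2-[5-(allyloxy)-2,2-dimethyl-2H-chromen-6-yl]-3-(3-methylbut-2-enyl)-4H-chromen-4-one | CC(C)=CCc1c(-c2ccc3c(c2OCC=C)C=CC(C)(C)O3)oc2cc(OCC=C)cc(OCC=C)c2c1=O | intermediate
12 | kuwanon B, 5,7-dihydroxy-2-(5-hydroxy-2,2-dimethyl-2H-chromen-6-yl)-3-(3-methylbut-2-enyl)-4H-chromen-4-one | CC(C)=CCc1c(-c2ccc3c(c2O)C=CC(C)(C)O3)oc2cc(O)cc(O)c2c1=O | target

**Step count**
Total steps: 6. Longest linear sequence: 6 steps, from 2,4-dihydroxyacetophenone 1 to kuwanon B 12.

**Steps most likely to fail**

1. Step 4. The hindered, α-substituted enolate may be acylated on oxygen instead of carbon, or the amide base may consume the acid chloride, so that the C3–C4 bond is not formed cleanly. Fallback: make the C–C bond by an aldol addition and adjust the oxidation level afterwards. Setting out from 6, its lithium enolate (LiN(iPr)2, THF, −78 °C) would be added to purchased 2,4,6-trifluorobenzaldehyde and quenched cold to give the β-hydroxy ketone 1-[5-(allyloxy)-2,2-dimethyl-2H-chromen-6-yl]-2-[hydroxy(2,4,6-trifluorophenyl)methyl]-5-methylhex-4-en-1-one F1 as a mixture of diastereomers, all of which converge. Oxidation with Dess–Martin periodinane (NaHCO3, CH2Cl2) should give the diketone 8, now isolated, and K2CO3 in DMF at 70 °C would close ring C, so the fallback comes back to the route at 8 and then 9.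

2. Step 5. The second fluoride exchange may stall once the first allyloxy group has weakened the activation by the carbonyl, or the alkoxide may add at C2 and open ring C with retro-Claisen cleavage. Fallback: bring the two ring A oxygens in before ring closure, so that the flavone never meets an alkoxide. Purchased 5-fluororesorcinol would be bis-allylated (allyl bromide, K2CO3, DMF) to 1,3-bis(allyloxy)-5-fluorobenzene F2. Vilsmeier–Haack formylation (POCl3, DMF) ortho to fluorine would give 2,4-bis(allyloxy)-6-fluorobenzaldehyde F3. Pinnick oxidation (NaClO2, NaH2PO4, 2-methylbut-2-ene, t-BuOH/water) would give 2,4-bis(allyloxy)-6-fluorobenzoic acid F4, and oxalyl chloride with catalytic DMF in CH2Cl2 would give 2,4-bis(allyloxy)-6-fluorobenzoyl chloride F5. Setting out from 6, its lithium enolate would be acylated by F5 under the step 4 conditions to the 1,3-diketone 1-[5-(allyloxy)-2,2-dimethyl-2H-chromen-6-yl]-3-[2,4-bis(allyloxy)-6-fluorophenyl]-2-(3-methylbut-2-enyl)propane-1,3-dione F6. Displacement of its single ortho fluoride (K2CO3, DMF, 100 °C) would give the tris-allyl ether directly, so the fallback comes back to the route at 11.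

3. Step 3. Proton exchange between the product ketone and unreacted enolate may lead to double prenylation and recovered methyl ketone. Fallback: alkylate an azaenolate, which stops at the monoalkyl stage. Setting out from 4, condensation with N,N-dimethylhydrazine (EtOH, catalytic AcOH, reflux) would give 1-[5-(allyloxy)-2,2-dimethyl-2H-chromen-6-yl]ethan-1-one N,N-dimethylhydrazone F7. Metalation with LiN(iPr)2 (THF, 0 °C) and alkylation with 5 at −78 °C would give 1-[5-(allyloxy)-2,2-dimethyl-2H-chromen-6-yl]-5-methylhex-4-en-1-one N,N-dimethylhydrazone F8. Two-phase hydrolysis with saturated aqueous oxalic acid and diethyl ether at 25 °C would release the ketone, so the fallback comes back to the route at 6.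

**Further compounds**
F1 | step 4 | 1-[5-(allyloxy)-2,2-dimethyl-2H-chromen-6-yl]-2-[hydroxy(2,4,6-trifluorophenyl)methyl]-5-methylhex-4-en-1-one (racemic mixture of diastereomers) | CC(C)=CCC(C(O)c1c(F)cc(F)cc1F)C(=O)c1ccc2c(c1OCC=C)C=CC(C)(C)O2
F2 | step 5 | 1,3-bis(allyloxy)-5-fluorobenzene | C=CCOc1cc(F)cc(OCC=C)c1
F3 | step 5 | 2,4-bis(allyloxy)-6-fluorobenzaldehyde | O=Cc1c(F)cc(OCC=C)cc1OCC=C
F4 | step 5 | 2,4-bis(allyloxy)-6-fluorobenzoic acid | OC(=O)c1c(F)cc(OCC=C)cc1OCC=C
F5 | step 5 | 2,4-bis(allyloxy)-6-fluorobenzoyl chloride | O=C(Cl)c1c(F)cc(OCC=C)cc1OCC=C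
F6 | step 5 | 1-[5-(allyloxy)-2,2-dimethyl-2H-chromen-6-yl]-3-[2,4-bis(allyloxy)-6-fluorophenyl]-2-(3-methylbut-2-enyl)propane-1,3-dione (racemic, present as its enolate) | CC(C)=CCC(C(=O)c1c(F)cc(OCC=C)cc1OCC=C)C(=O)c1ccc2c(c1OCC=C)C=CC(C)(C)O2
F7 | step 3 | 1-[5-(allyloxy)-2,2-dimethyl-2H-chromen-6-yl]ethan-1-one N,N-dimethylhydrazone (C=N geometry not controlled and of no consequence) | CC(=NN(C)C)c1ccc2c(c1OCC=C)C=CC(C)(C)O2
F8 | step 3 | 1-[5-(allyloxy)-2,2-dimethyl-2H-chromen-6-yl]-5-methylhex-4-en-1-one N,N-dimethylhydrazone (C=N geometry not controlled and of no consequence) | CC(C)=CCCC(=NN(C)C)c1ccc2c(c1OCC=C)C=CC(C)(C)O2
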